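Before setting the closed flask against the tank and the dosed run, I wanted one figure that would also serve a neighbour of Thursday's flask read at 80 s.

    initiator → 2 initiating radical (k1 = 0.00390 s⁻¹)
    free monomer + initiating radical → growing radical + monomer in chains (k2 = 1.17 × 10⁶ L mol⁻¹ s⁻¹)
    free monomer + growing radical → monomer in chains + growing radical, rate k3*[growing radical]*[free monomer] (k3 = 40100 L mol⁻¹ s⁻¹)
    2 growing radical → dead chain (k4 = 1.3 × 10⁸ L mol⁻¹ s⁻¹)
    free monomer ⇌ dormant form (K5 = 2.38, k5 = 0.00800 s⁻¹)

all flasks: initiator 3.7 mol%

|  | free monomer | remark | time |
|---|---|---|---|
| Friday's | 14 mM | one stirred flow tank at steady state, fed with the mixture as stated, mean residence time 5.0 min |  |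
| Saturday's | 14 mM (fed, over 5.00 min) | all but free monomer at the start; free monomer goes in evenly over 5.00 min, the run ends at 5.0 min | 5.0 min |
| Thursday's | 14 mM | a closed flask charged with all of it at once and left for 5.0 min | 5.0 min |

- order of the set-ups by the amount of monomer in chains at the outlet or at the end, in percent of the free monomer put in, highest first (Friday's / Saturday's / Thursday's)
- amount of monomer in chains at the outlet or at the end, in percent of the free monomer put in, Friday's
- amount of monomer in chains at the outlet or at the end, in percent of the free monomer put in, Saturday's
- amount of monomer in chains at the outlet or at the end, in percent of the free monomer put in, Thursday's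

- a doubled species enters its step squared and goes two at a time
- the stated concentrations are those of everything mixed, before any reaction; amounts are the same in each set-up
- the feed brings no volume worth counting
- run time (Saturday's): 5.0 min

I froze [growing radical]. Setting making equal to loss puts [growing radical] at the square root of the initiator decay constant times [initiator] over the termination constant, starting at 1.25 × 10⁻⁴ mM. Its lifetime against termination at that level, 0.0309 s, is far shorter than the initiator half-life of 3.0 min, so the freeze is fair. Propagation is then pseudo-first-order, starting at 0.00500 s⁻¹ and fading with the square root of [initiator].

Integrated over Thursday's run, that frequency gives 1.14. Initiation adds 5.10% of the charge, one free monomer per initiating radical. With no dormant form, the upper bound is 73.0%. With the dormant form at equilibrium from the first moment, the free share of free monomer plus dormant form is 0.296, and the lower bound is 33.6%.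

The relaxation half-life of 1.02 min is shorter than the run but not negligible, so I let the free share relax from one towards equilibrium, leaving out the drain by chains. Weighting the frequency by that share and integrating gives 0.595, the chain dose: the e-foldings suffered by free monomer and dormant form together. The tightened ceiling is 50.0%. I took the bracket no further than Thursday's.

The forecast gave Thursday's > Friday's > Saturday's, with 45.5%, 34.4% and 28.2% in that order, saying of Saturday's that “much of its monomer arrives late”. Its Thursday's figure lies inside my bracket.

The simulation gave Thursday's > Friday's > Saturday's, with 45.4%, 34.4% and 28.2% in that order, so Thursday's stands 4.5 percentage points under the ceiling. In Thursday's flask, the turning of free monomer into dormant form had reached the middle of its turnover by 0.556 min. Propagation ran on to the end, when 13.7% free monomer stood beside 40.9% dormant form and 31.0% of the initiator. For the neighbour read at 80 s, the chain dose is 0.283, against 0.595 for the full run, and the ceiling is 26.6%. That neighbour flask held 25.8% monomer in chains.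

The numbers are those of an exercise, and the outcome is calculated.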